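**Plan**

- The benzo ring C4a'–C8a' of the primed chroman-2-one carries oxygen on C5', C6', C7', C8' and C8a' and carbon only on C4a'. It therefore divides into a squarate-derived cyclobutenone (C6', C7', C8', C8a') and an ynol ether (C5', C4a'). After eight O-dealkylations the retrosynthesis cuts C4a'–C8a', C5'–C6', C8'–C8a' and O1'–C2' in one step.
- The ynol ether precursor already holds the unprimed lactone and all four stereocentres. It is cut at O1–C2/C3–C4 (quinone methide annulation), C3–C3' (enolate alkylation with a bromoacetate) and C4'–C(sp) (conjugate addition of ethoxyacetylide).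
- Forward: chain C2'–C3'–C4'–C≡C–OEt, then the C3/C2 unit, then the unprimed benzopyranone ring, then the primed benzene and pyranone rings together, then global dealkylation.
- Stereochemistry: C4' by chromatographic resolution of the two imides formed from the racemic acid salt and (R)-4-benzyloxazolidin-2-one; C3' by Evans alkylation under the same auxiliary; C3 and C4 (cis) by a chiral triazolylidene in the quinone methide annulation. The key step creates no stereocentre, runs without acid or base, and expels the auxiliary in its lactonisation.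

Key step: step 13

Assumption: chroman-2-one numbering is used for both halves (unprimed = 5,7-dioxygenated, primed = 5,6,7,8-tetraoxygenated), also in open-chain precursors; the antipode of the aminoindanol triazolium salt in step 10 is the one that exposes the Si face of the enolate carbon, to be fixed on a model acyl imidazole.

**Route**

Step 1
Reactants: 1 4-methoxybenzaldehyde; 2 methyl 2-(phenylsulfonyl)acetate
Product: 3 methyl (E)-3-(4-methoxyphenyl)-2-(phenylsulfonyl)prop-2-enoate
Conditions: piperidine (cat.), AcOH (cat.), toluene, reflux, Dean–Stark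
Reagents that add atoms: none
Why: Knoevenagel condensation of the doubly activated methylene of 2 with the aldehyde should give the (E)-alkene (aryl trans to the sulfonyl group), with no stereocentre formed.

Step 2
Reactants: 3 methyl (E)-3-(4-methoxyphenyl)-2-(phenylsulfonyl)prop-2-enoate; 4 ethoxyacetylene
Product: 6 methyl 5-ethoxy-3-(4-methoxyphenyl)-2-(phenylsulfonyl)pent-4-ynoate (racemic; both epimers at the sulfonyl carbon), via ethoxyethynyl Grignard reagent 5 (not isolated)
Conditions: EtMgBr, THF, 0 °C to rt; then 3, −40 to 0 °C; aq. NaHCO3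
Reagents that add atoms: none
Why: Deprotonation of 4 gives alkynyl Grignard reagent 5, which adds in conjugate (Michael) fashion to the doubly activated alkene of 3, forming C4' as a racemate and a sulfonyl ester adduct that, unlike adducts of more acidic 1,3-dicarbonyl acceptors, is too weak a carbon acid to protonate the ynol ether.

Step 3
Reactants: 6 methyl 5-ethoxy-3-(4-methoxyphenyl)-2-(phenylsulfonyl)pent-4-ynoate
Product: 7 methyl 5-ethoxy-3-(4-methoxyphenyl)pent-4-ynoate (racemic)
Conditions: Mg, MeOH, 0 °C to rt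
Reagents that add atoms: none
Why: Reductive desulfonylation, in which electron transfer from magnesium cleaves the C–S bond alpha to the ester and methanol protonates the resulting enolate, proceeds in a basic medium that should leave the ynol ether and the isolated triple bond untouched.

Step 4
Reactants: 7 methyl 5-ethoxy-3-(4-methoxyphenyl)pent-4-ynoate
Product: 8 lithium 5-ethoxy-3-(4-methoxyphenyl)pent-4-ynoate (racemic)
Conditions: LiOH, THF/MeOH/H2O, 0 °C to rt; evaporation, toluene azeotrope
Reagents that add atoms: lithium hydroxide, [Li+].[OH-]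
Why: Saponification of the methyl ester is routine, and the acid is kept as its lithium salt because a free carboxylic acid would add across the ynol ether.

Step 5
Reactants: 8 lithium 5-ethoxy-3-(4-methoxyphenyl)pent-4-ynoate; 9 (R)-4-benzyl-1,3-oxazolidin-2-one
Product: 11 (4R)-4-benzyl-3-[(3R)-5-ethoxy-3-(4-methoxyphenyl)pent-4-ynoyl]-1,3-oxazolidin-2-one, via mixed pivalic anhydride 10 (not isolated)
Conditions: t-BuCOCl, THF, −20 °C; then 9, Et3N, LiCl, −20 °C to rt; chromatography
Reagents that add atoms: none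
Why: The carboxylate forms mixed anhydride 10, which N-acylates the oxazolidinone (standard auxiliary attachment), and the two imides arising from the racemic acid differ at C4' and should separate by chromatography, the (3R) isomer being kept (assignment by X-ray or correlation) so that C4' is secured by resolution.

Step 6
Reactants: 11 (4R)-4-benzyl-3-[(3R)-5-ethoxy-3-(4-methoxyphenyl)pent-4-ynoyl]-1,3-oxazolidin-2-one; 12 allyl bromoacetate
Product: 14 prop-2-enyl (3R,4R)-3-[(4R)-4-benzyl-2-oxo-1,3-oxazolidine-3-carbonyl]-6-ethoxy-4-(4-methoxyphenyl)hex-5-ynoate, via sodium enolate 13 (not isolated)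
Conditions: NaN(SiMe3)2, THF, −78 °C; then 12, −78 to −40 °C
Reagents that add atoms: none
Why: In this Evans alkylation the chelated Z enolate 13 is attacked on the face opposite the benzyl group, which sets C3', and that face is also anti to the C4' aryl group in the allylic-strain-minimised conformer, so auxiliary and substrate should be matched.

Step 7
Reactants: 14 prop-2-enyl (3R,4R)-3-[(4R)-4-benzyl-2-oxo-1,3-oxazolidine-3-carbonyl]-6-ethoxy-4-(4-methoxyphenyl)hex-5-ynoate
Product: 15 potassium (3R,4R)-3-[(4R)-4-benzyl-2-oxo-1,3-oxazolidine-3-carbonyl]-6-ethoxy-4-(4-methoxyphenyl)hex-5-ynoate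
Conditions: Pd(PPh3)4 (3 mol %), potassium 2-ethylhexanoate, EtOAc/CH2Cl2, rt
Reagents that add atoms: potassium 2-ethylhexanoate, [K+].[O-]C(=O)C(CC)CCCC
Why: Tsuji–Trost deallylation through a π-allyl complex formed from the zerovalent palladium complex, with 2-ethylhexanoate as allyl acceptor, should deliver the potassium carboxylate directly under neutral conditions, again avoiding a free acid next to the ynol ether.

Step 8
Reactants: 16 2-hydroxy-4,6-dimethoxybenzaldehyde; 17 4-methoxyphenylmagnesium bromide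
Product: 18 2-[hydroxy(4-methoxyphenyl)methyl]-3,5-dimethoxyphenol (racemic)
Conditions: THF, 0 °C to rt (2.2 equiv of 17); pH 7 buffer
Reagents that add atoms: none
Why: Grignard addition to the aldehyde, after the first equivalent of 17 has deprotonated the phenol, gives the racemic benzhydrol, whose configuration is irrelevant because this carbon becomes trigonal in the quinone methide.

Step 9
Reactants: 18 2-[hydroxy(4-methoxyphenyl)methyl]-3,5-dimethoxyphenol
Product: 19 3,5-dimethoxy-2-[(4-methoxyphenyl)(4-methylphenylsulfonyl)methyl]phenol (racemic)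
Conditions: 4-MeC6H4SO2Na, HCO2H/H2O, rt
Reagents that add atoms: sodium 4-methylbenzenesulfinate, [Na+].[O-]S(=O)c1ccc(C)cc1
Why: Acid-promoted ionisation of the electron-rich benzhydrol and S-alkylation of the sulfinate (SN1 substitution) should give a storable sulfone from which base releases the quinone methide.

Step 10
Reactants: 15 potassium (3R,4R)-3-[(4R)-4-benzyl-2-oxo-1,3-oxazolidine-3-carbonyl]-6-ethoxy-4-(4-methoxyphenyl)hex-5-ynoate; 19 3,5-dimethoxy-2-[(4-methoxyphenyl)(4-methylphenylsulfonyl)methyl]phenol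
Product: 22 (4R)-4-benzyl-3-{(2S,3R)-2-[(3S,4R)-5,7-dimethoxy-4-(4-methoxyphenyl)-2-oxochroman-3-yl]-5-ethoxy-3-(4-methoxyphenyl)pent-4-ynoyl}-1,3-oxazolidin-2-one, via acyl imidazole 20 (not isolated), via quinone methide 21 (not isolated)
Conditions: CDI, imidazole·HCl, THF, rt; then 19, chiral N-mesityl aminoindanol triazolium chloride (20 mol %), Cs2CO3, THF, 0 °C to rt
Reagents that add atoms: none
Why: In this N-heterocyclic carbene catalysed [4+2] annulation, acyl transfer from 20 to the carbene and deprotonation give a Z azolium enolate that adds by an endo Michael–lactonisation path to quinone methide 21 (released from 19 by base), the catalyst directing the Re face of C4 onto the Si face of the enolate carbon so that C3 (S) and C4 (R) arise together and cis, while allylic strain keeps the imide α-hydrogen at C3' from enolising.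

Step 11
Reactants: 23 dimethyl squarate
Product: 24 4-hydroxy-2,3-dimethoxycyclobut-2-en-1-one (racemic)
Conditions: LiAlH(OtBu)3, THF, −78 °C; aq. Rochelle salt
Reagents that add atoms: none
Why: 1,2-Reduction of one carbonyl of the squarate, a vinylogous ester that takes up only one hydride at low temperature, gives the racemic hydroxycyclobutenone, whose stereocentre is lost later on aromatisation.

Step 12
Reactants: 24 4-hydroxy-2,3-dimethoxycyclobut-2-en-1-one
Product: 25 2,3,4-trimethoxycyclobut-2-en-1-one (racemic)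
Conditions: MeI, Ag2O, CH2Cl2, rt, dark
Reagents that add atoms: iodomethane, CI
Why: O-Methylation under neutral silver oxide conditions (Williamson type) avoids both the free alkoxide, which would trigger ring opening, and acid, which would eliminate methanol.

Step 13
Reactants: 22 (4R)-4-benzyl-3-{(2S,3R)-2-[(3S,4R)-5,7-dimethoxy-4-(4-methoxyphenyl)-2-oxochroman-3-yl]-5-ethoxy-3-(4-methoxyphenyl)pent-4-ynoyl}-1,3-oxazolidin-2-one; 25 2,3,4-trimethoxycyclobut-2-en-1-one
Product: 31 (3S,4R,3'S,4'R)-5'-ethoxy-5,6',7,7',8'-pentamethoxy-4,4'-bis(4-methoxyphenyl)-[3,3'-bichromane]-2,2'-dione, via vinylketene 26 (not isolated), via vinylcyclobutenone 27 (not isolated), via dienylketene 28 (not isolated), via cyclohexadienone 29 (not isolated), via phenol 30 (not isolated)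
Conditions: 25 (2.5 equiv), toluene (0.4 M), 80 °C, argon; then 2-pyridone (0.2 equiv), 80 °C
Reagents that add atoms: none
Why: Thermal 4π opening of 25 (C4 methoxy rotating outward) gives vinylketene 26, whose carbonyl carbon is attacked by the nucleophilic alkyne carbon of 22 (the one bearing C4') in a regiospecific [2+2] that forms C4a'–C8a' and C5'–C6' (27). A second 4π opening, again with methoxy outward and the vinyl group inward, gives dienylketene 28, which closes C8'–C8a' by thermal disrotatory 6π electrocyclisation to 29 and tautomerises to phenol 30. The closest known reaction type is the Danheiser benzannulation of cyclobutenones with alkoxyalkynes, here with a fully oxygenated, squarate-derived cyclobutenone. The benzene ring thus closes by 6π electrocyclisation, and the pyranone by 6-exo-trig attack of the C8a' hydroxyl on the activated imide carbonyl C2', which expels the oxazolidinone and forms O1'–C2'. No stereocentre is created, and the neutral medium should leave the four existing ones, in particular the epimerisable cis C3 and C3' centres, untouched. The step needs only regioselectivity, fixed by the polarity match between the ynol ether β-carbon and the ketene carbonyl, and a temperature (80 °C) below the retro-ene loss of ethylene from the ethyl ynol ether.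

Step 14
Reactants: 31 (3S,4R,3'S,4'R)-5'-ethoxy-5,6',7,7',8'-pentamethoxy-4,4'-bis(4-methoxyphenyl)-[3,3'-bichromane]-2,2'-dione
Product: 32 (3S,4R,3'S,4'R)-5,5',6',7,7',8'-hexahydroxy-4,4'-bis(4-hydroxyphenyl)-[3,3'-bichromane]-2,2'-dione
Conditions: BBr3 (excess), CH2Cl2, −78 °C to rt; degassed MeOH/H2O, argon
Reagents that add atoms: none
Why: Lewis acid mediated ether cleavage by BBr3 removes the seven methyl groups and the ethyl group as alkyl bromides while the aryl lactones persist, and the acidic, oxygen-free work-up should avoid enolisation of the cis C3/C3' centres and oxidation of the tetrahydroxylated ring.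

**Compound list**

1 | 4-methoxybenzaldehyde | COc1ccc(C=O)cc1 | starting material
2 | methyl 2-(phenylsulfonyl)acetate | COC(=O)CS(=O)(=O)c1ccccc1 | starting material
3 | methyl (E)-3-(4-methoxyphenyl)-2-(phenylsulfonyl)prop-2-enoate | COC(=O)/C(=C\c1ccc(OC)cc1)S(=O)(=O)c1ccccc1 | intermediate
4 | ethoxyacetylene | CCOC#C | starting material
5 | (ethoxyethynyl)magnesium bromide | CCOC#C[Mg]Br | intermediate
6 | methyl 5-ethoxy-3-(4-methoxyphenyl)-2-(phenylsulfonyl)pent-4-ynoate (racemic, both epimers) | CCOC#CC(c1ccc(OC)cc1)C(C(=O)OC)S(=O)(=O)c1ccccc1 | intermediate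
7 | methyl 5-ethoxy-3-(4-methoxyphenyl)pent-4-ynoate (racemic) | CCOC#CC(CC(=O)OC)c1ccc(OC)cc1 | intermediate
8 | lithium 5-ethoxy-3-(4-methoxyphenyl)pent-4-ynoate (racemic) | [Li+].[O-]C(=O)CC(C#COCC)c1ccc(OC)cc1 | intermediate
9 | (R)-4-benzyl-1,3-oxazolidin-2-one | O=C1N[C@H](Cc2ccccc2)CO1 | starting material
10 | 5-ethoxy-3-(4-methoxyphenyl)pent-4-ynoic pivalic anhydride (racemic) | CC(C)(C)C(=O)OC(=O)CC(C#COCC)c1ccc(OC)cc1 | intermediate
11 | (4R)-4-benzyl-3-[(3R)-5-ethoxy-3-(4-methoxyphenyl)pent-4-ynoyl]-1,3-oxazolidin-2-one | O=C(C[C@H](c1ccc(OC)cc1)C#COCC)N1[C@H](Cc2ccccc2)COC1=O | intermediate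
12 | allyl bromoacetate (prop-2-enyl 2-bromoacetate) | C=CCOC(=O)CBr | starting material
13 | sodium (Z)-enolate of 11 | [Na+].[O-]/C(=C\[C@H](c1ccc(OC)cc1)C#COCC)N1[C@H](Cc2ccccc2)COC1=O | intermediate
14 | prop-2-enyl (3R,4R)-3-[(4R)-4-benzyl-2-oxo-1,3-oxazolidine-3-carbonyl]-6-ethoxy-4-(4-methoxyphenyl)hex-5-ynoate | C=CCOC(=O)C[C@@H](C(=O)N1[C@H](Cc2ccccc2)COC1=O)[C@H](c1ccc(OC)cc1)C#COCC | intermediate
15 | potassium (3R,4R)-3-[(4R)-4-benzyl-2-oxo-1,3-oxazolidine-3-carbonyl]-6-ethoxy-4-(4-methoxyphenyl)hex-5-ynoate | [K+].[O-]C(=O)C[C@@H](C(=O)N1[C@H](Cc2ccccc2)COC1=O)[C@H](c1ccc(OC)cc1)C#COCC | intermediate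
16 | 2-hydroxy-4,6-dimethoxybenzaldehyde | COc1cc(O)c(C=O)c(OC)c1 | starting material
17 | 4-methoxyphenylmagnesium bromide | COc1ccc([Mg]Br)cc1 | starting material
18 | 2-[hydroxy(4-methoxyphenyl)methyl]-3,5-dimethoxyphenol (racemic) | COc1ccc(C(O)c2c(O)cc(OC)cc2OC)cc1 | intermediate
19 | 3,5-dimethoxy-2-[(4-methoxyphenyl)(4-methylphenylsulfonyl)methyl]phenol (racemic) | COc1ccc(C(c2c(O)cc(OC)cc2OC)S(=O)(=O)c2ccc(C)cc2)cc1 | intermediate
20 | (4R)-4-benzyl-3-[(2R,3R)-5-ethoxy-2-[2-(imidazol-1-yl)-2-oxoethyl]-3-(4-methoxyphenyl)pent-4-ynoyl]-1,3-oxazolidin-2-one | O=C(C[C@@H](C(=O)N1[C@H](Cc2ccccc2)COC1=O)[C@H](c1ccc(OC)cc1)C#COCC)n1ccnc1 | intermediate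
21 | 3,5-dimethoxy-6-(4-methoxybenzylidene)cyclohexa-2,4-dien-1-one (ortho-quinone methide, alkene geometry labile) | COC1=CC(=O)C(=Cc2ccc(OC)cc2)C(OC)=C1 | intermediate
22 | (4R)-4-benzyl-3-{(2S,3R)-2-[(3S,4R)-5,7-dimethoxy-4-(4-methoxyphenyl)-2-oxochroman-3-yl]-5-ethoxy-3-(4-methoxyphenyl)pent-4-ynoyl}-1,3-oxazolidin-2-one | O=C1Oc2cc(OC)cc(OC)c2[C@@H](c2ccc(OC)cc2)[C@H]1[C@@H](C(=O)N1[C@H](Cc2ccccc2)COC1=O)[C@H](c1ccc(OC)cc1)C#COCC | intermediate
23 | dimethyl squarate (3,4-dimethoxycyclobut-3-ene-1,2-dione) | COC1=C(OC)C(=O)C1=O | starting material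
24 | 4-hydroxy-2,3-dimethoxycyclobut-2-en-1-one (racemic) | COC1=C(OC)C(O)C1=O | intermediate
25 | 2,3,4-trimethoxycyclobut-2-en-1-one (racemic) | COC1C(OC)=C(OC)C1=O | intermediate
26 | (Z)-2,3,4-trimethoxybuta-1,3-dien-1-one (trimethoxyvinylketene) | CO/C=C(OC)/C(OC)=C=O | intermediate
27 | [2+2] adduct: 3-ethoxy-4-methoxy-4-[(Z)-1,2-dimethoxyethenyl]cyclobut-2-en-1-one carrying at C2 the C4' side chain of 22 (both epimers at ring C4) | O=C1Oc2cc(OC)cc(OC)c2[C@@H](c2ccc(OC)cc2)[C@H]1[C@@H](C(=O)N1[C@H](Cc2ccccc2)COC1=O)[C@H](c1ccc(OC)cc1)C1=C(OCC)C(OC)(/C(OC)=C/OC)C1=O | intermediate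
28 | (3Z,5Z)-3-ethoxy-4,5,6-trimethoxyhexa-1,3,5-trien-1-one carrying at C2 the C4' side chain of 22 (dienylketene) | O=C1Oc2cc(OC)cc(OC)c2[C@@H](c2ccc(OC)cc2)[C@H]1[C@@H](C(=O)N1[C@H](Cc2ccccc2)COC1=O)[C@H](c1ccc(OC)cc1)C(=C=O)/C(OCC)=C(OC)\C(OC)=C\OC | intermediate
29 | 3-ethoxy-4,5,6-trimethoxycyclohexa-2,4-dien-1-one carrying at C2 the C4' side chain of 22 (both epimers at ring C6) | O=C1Oc2cc(OC)cc(OC)c2[C@@H](c2ccc(OC)cc2)[C@H]1[C@@H](C(=O)N1[C@H](Cc2ccccc2)COC1=O)[C@H](c1ccc(OC)cc1)C1=C(OCC)C(OC)=C(OC)C(OC)C1=O | intermediate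
30 | (4R)-4-benzyl-3-{(2S,3R)-2-[(3S,4R)-5,7-dimethoxy-4-(4-methoxyphenyl)-2-oxochroman-3-yl]-3-(2-ethoxy-6-hydroxy-3,4,5-trimethoxyphenyl)-3-(4-methoxyphenyl)propanoyl}-1,3-oxazolidin-2-one | O=C1Oc2cc(OC)cc(OC)c2[C@@H](c2ccc(OC)cc2)[C@H]1[C@@H](C(=O)N1[C@H](Cc2ccccc2)COC1=O)[C@H](c1ccc(OC)cc1)c1c(OCC)c(OC)c(OC)c(OC)c1O | intermediate
31 | (3S,4R,3'S,4'R)-5'-ethoxy-5,6',7,7',8'-pentamethoxy-4,4'-bis(4-methoxyphenyl)-[3,3'-bichromane]-2,2'-dione | O=C1Oc2cc(OC)cc(OC)c2[C@@H](c2ccc(OC)cc2)[C@H]1[C@H]1C(=O)Oc2c(OC)c(OC)c(OC)c(OCC)c2[C@H]1c1ccc(OC)cc1 | intermediate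
32 | (3S,4R,3'S,4'R)-5,5',6',7,7',8'-hexahydroxy-4,4'-bis(4-hydroxyphenyl)-[3,3'-bichromane]-2,2'-dione | O=C1Oc2cc(O)cc(O)c2[C@@H](c2ccc(O)cc2)[C@H]1[C@H]1C(=O)Oc2c(O)c(O)c(O)c(O)c2[C@H]1c1ccc(O)cc1 | target

**Step count**

Total steps: 14. Longest linear sequence: 10 steps (steps 1 to 7, 10, 13, 14).

**Steps most likely to fail**

Step 13. The intermolecular [2+2] at the doubly branched alkyne of 22 may be outrun by reclosure or dimerisation of the vinylketene. Forcing the temperature would bring retro-ene loss of ethylene from the ynol ether, and a day of heating may erode the cis unprimed lactone. The fallback reverses the order of ring construction. It sets out from 14 and 25, and the benzannulation is run on this smaller imide under the same conditions, with light-assisted ring opening of 25 at 20 °C if heat alone does not suffice. It passes through the vinylcyclobutenone F1, the dienylketene F2, the cyclohexadienone F3 and the hydroxy imide F4 to the primed lactone allyl ester F5, with the auxiliary expelled. Deallylation as in step 7 gives the potassium carboxylate F6. Activation to the acyl imidazole F7 and the quinone methide annulation of step 10 (19, same catalyst, K2CO3 at 0 °C to spare the cis C3' centre) rejoin the route at 31.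

Step 10. The catalyst may be mismatched with the neighbouring C3' centre. Addition to the peri-methoxylated quinone methide may proceed stepwise and lose the cis relationship. The carbonate base may epimerise C3. The fallback sets out from 15 and 19 and replaces cycloaddition control of C3 by equilibration and kinetic protonation. The crude annulation product is first driven with DBU to the thermodynamically favoured trans lactone F8, the C3 epimer of 22. KN(SiMe3)2 in THF at −78 °C then removes the lactone α-hydrogen, the most acidic one because the imide α-hydrogen is held in the imide plane. Quenching with 2,6-di-tert-butylphenol delivers the proton to the face opposite the pseudo-axial C4 aryl group, which returns the cis lactone 22.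

Step 14. Cleavage of the flanked C5' ethyl ether may be incomplete, and the pentaoxygenated ring may oxidise in air during aqueous work-up and chromatography. The fallback sets out from 31 and changes the isolation to a protected form. After BBr3 and methanol quench under argon the residue is acetylated at once (Ac2O, pyridine, 0 °C) to the octaacetate F9, which can be purified and checked for complete dealkylation. Acid methanolysis (HCl in MeOH, 0 °C to rt, argon) then releases the phenols without base, any opened lactone closing again on concentration, and returns to 32.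

**Further compounds**

F1 | step 13 | prop-2-enyl (3R,4R)-3-[(4R)-4-benzyl-2-oxo-1,3-oxazolidine-3-carbonyl]-4-{3-ethoxy-4-methoxy-4-[(Z)-1,2-dimethoxyethenyl]-1-oxocyclobut-2-en-2-yl}-4-(4-methoxyphenyl)butanoate (vinylcyclobutenone) | C=CCOC(=O)C[C@@H](C(=O)N1[C@H](Cc2ccccc2)COC1=O)[C@H](c1ccc(OC)cc1)C1=C(OCC)C(OC)(/C(OC)=C/OC)C1=O
F2 | step 13 | dienylketene from 14: (3Z,5Z)-3-ethoxy-4,5,6-trimethoxyhexa-1,3,5-trien-1-one carrying at C2 the C4' side chain of 14 | C=CCOC(=O)C[C@@H](C(=O)N1[C@H](Cc2ccccc2)COC1=O)[C@H](c1ccc(OC)cc1)C(=C=O)/C(OCC)=C(OC)\C(OC)=C\OC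
F3 | step 13 | cyclohexadienone from 14: 3-ethoxy-4,5,6-trimethoxycyclohexa-2,4-dien-1-one carrying at C2 the C4' side chain of 14 | C=CCOC(=O)C[C@@H](C(=O)N1[C@H](Cc2ccccc2)COC1=O)[C@H](c1ccc(OC)cc1)C1=C(OCC)C(OC)=C(OC)C(OC)C1=O
F4 | step 13 | prop-2-enyl (3R,4R)-3-[(4R)-4-benzyl-2-oxo-1,3-oxazolidine-3-carbonyl]-4-(2-ethoxy-6-hydroxy-3,4,5-trimethoxyphenyl)-4-(4-methoxyphenyl)butanoate (hydroxy imide) | C=CCOC(=O)C[C@@H](C(=O)N1[C@H](Cc2ccccc2)COC1=O)[C@H](c1ccc(OC)cc1)c1c(OCC)c(OC)c(OC)c(OC)c1O
F5 | step 13 | prop-2-enyl 2-[(3R,4R)-5-ethoxy-6,7,8-trimethoxy-4-(4-methoxyphenyl)-2-oxochroman-3-yl]acetate | C=CCOC(=O)C[C@H]1C(=O)Oc2c(OC)c(OC)c(OC)c(OCC)c2[C@H]1c1ccc(OC)cc1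
F6 | step 13 | potassium 2-[(3R,4R)-5-ethoxy-6,7,8-trimethoxy-4-(4-methoxyphenyl)-2-oxochroman-3-yl]acetate | [K+].[O-]C(=O)C[C@H]1C(=O)Oc2c(OC)c(OC)c(OC)c(OCC)c2[C@H]1c1ccc(OC)cc1
F7 | step 13 | (3R,4R)-5-ethoxy-3-[2-(imidazol-1-yl)-2-oxoethyl]-6,7,8-trimethoxy-4-(4-methoxyphenyl)chroman-2-one | O=C(C[C@H]1C(=O)Oc2c(OC)c(OC)c(OC)c(OCC)c2[C@H]1c1ccc(OC)cc1)n1ccnc1
F8 | step 10 | (4R)-4-benzyl-3-{(2S,3R)-2-[(3R,4R)-5,7-dimethoxy-4-(4-methoxyphenyl)-2-oxochroman-3-yl]-5-ethoxy-3-(4-methoxyphenyl)pent-4-ynoyl}-1,3-oxazolidin-2-one (trans lactone) | O=C1Oc2cc(OC)cc(OC)c2[C@@H](c2ccc(OC)cc2)[C@@H]1[C@@H](C(=O)N1[C@H](Cc2ccccc2)COC1=O)[C@H](c1ccc(OC)cc1)C#COCC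
F9 | step 14 | octaacetate of 32: (3S,4R,3'S,4'R)-5,5',6',7,7',8'-hexaacetoxy-4,4'-bis(4-acetoxyphenyl)-[3,3'-bichromane]-2,2'-dione | O=C1Oc2cc(OC(C)=O)cc(OC(C)=O)c2[C@@H](c2ccc(OC(C)=O)cc2)[C@H]1[C@H]1C(=O)Oc2c(OC(C)=O)c(OC(C)=O)c(OC(C)=O)c(OC(C)=O)c2[C@H]1c1ccc(OC(C)=O)cc1
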